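The whole plan rests on making ring A last, on a finished 4-pyranone. The three oxygen substituents of ring A (C5, C7, C8a) are 1,3,5-related and the ring is annulated along C4a–C8a. C5 can therefore be read as a ketene carbonyl carbon, C7 as the alkoxy carbon of methoxyacetylene, and C8a=C4a as a C=C bond of the pyranone. The precursor is a 6-diazoacetyl-4-pyranone that already holds the complete (S)-silyloxy ester side chain. Its photochemical Wolff rearrangement, (2+2) capture by the ynol ether and a thermal 4π/6π cascade should forge C5–C6, C7–C8 and C4a–C5 (plus C8–C8a through the 1,2-shift) in one operation. The precursor comes from two short fragments joined by cross-metathesis.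

Key step: step 10

Remark on numbering: chromone numbering is used for ring A. Pyranone C6 and C5 of precursor 15 become C8a and C4a.
Remark on descriptors: the carbinol carbon keeps the same spatial arrangement from 10 to 24. It is called R in 10–12 because a vinyl group outranks CH2CO2Me, and S once that alkene is saturated.
Assumption: ethereal CH2N2 is generated separately from N-methyl-N-nitroso-p-toluenesulfonamide and KOH and used as a stock solution.

Step 1
Reactants: 1 acetylacetone (pentane-2,4-dione); 2 allyl bromide
Product: 3 oct-7-ene-2,4-dione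
Conditions: LiN(iPr)2 (LDA, 2.1 equiv), THF, 0 °C; 2 (1.0 equiv), 0 °C → rt; 1 M HCl
Reagents that add atoms: none
Why: γ-Alkylation of a 1,3-diketone after twofold deprotonation, in which the terminal carbanion is by far the more nucleophilic site, so the reactive allylic bromide should be taken up only at C1.

Step 2
Reactants: 3 oct-7-ene-2,4-dione; 4 dibenzyl oxalate
Product: 6 benzyl 6-(but-3-en-1-yl)-4-oxo-4H-pyran-2-carboxylate, via benzyl 2,4,6-trioxodec-9-enoate 5 (not isolated)
Conditions: NaH (3 equiv), BnOH (cat.), THF, 0 °C → rt; 1 M HCl; crude 5, TsOH·H2O (cat.), toluene, reflux, Dean–Stark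
Reagents that add atoms: none
Why: Crossed Claisen condensation with a non-enolisable oxalate under equilibrating alkoxide conditions should settle on the unhindered methyl terminus of 3, because the doubly enolised 2,4,6-trioxo ester is the thermodynamic sink, and acid-catalysed cyclodehydration of such a 1,3,5-tricarbonyl chain is the classical entry to 4-pyranone-2-carboxylates; the benzyl ester is chosen so that this carboxyl group can later be freed without touching the side-chain methyl ester.

Step 3
Reactants: 7 methyl acetate; 8 acrolein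
Product: 9 methyl (±)-3-hydroxypent-4-enoate
Conditions: LiN(iPr)2 (LDA, 1.05 equiv), THF, −78 °C; 8; AcOH, −78 °C
Reagents that add atoms: none
Why: Aldol addition of the lithium enolate of an acetate ester to an enal at −78 °C is kinetically 1,2-selective and should give the racemic allylic alcohol, whose configuration is sorted out in step 4.

Step 4
Reactants: 9 methyl (±)-3-hydroxypent-4-enoate
Product: 10 methyl (R)-3-hydroxypent-4-enoate
Conditions: Amano lipase PS (Burkholderia cepacia lipase), vinyl acetate (3 equiv), MTBE, 30 °C, run to just beyond half conversion; chromatography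
Reagents that add atoms: none
Why: Lipase-catalysed kinetic resolution by irreversible transesterification, in which the Kazlauskas rule (CH2CO2Me large, vinyl medium) predicts acetylation of the S alcohol, so that carrying the conversion past one half should leave the R alcohol, which has the spatial arrangement of the target carbinol, in high enantiomeric purity.

Step 5
Reactants: 10 methyl (R)-3-hydroxypent-4-enoate
Product: 11 methyl (R)-3-(tert-butyldimethylsilyloxy)pent-4-enoate
Conditions: TBSCl, imidazole, DMF, rt
Reagents that add atoms: tert-butyldimethylsilyl chloride, CC(C)(C)[Si](C)(C)Cl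
Why: Standard imidazole-promoted silylation of a secondary alcohol, which does not touch the C–O bond of the stereocentre; the silyl ether is needed because a free hydroxyl group would be acylated by the acid chloride in step 8 and by the ketene in step 10.

Step 6
Reactants: 6 benzyl 6-(but-3-en-1-yl)-4-oxo-4H-pyran-2-carboxylate; 11 methyl (R)-3-(tert-butyldimethylsilyloxy)pent-4-enoate
Product: 12 benzyl 6-[(3E,5R)-5-(tert-butyldimethylsilyloxy)-7-methoxy-7-oxohept-3-en-1-yl]-4-oxo-4H-pyran-2-carboxylate
Conditions: 6 (2 equiv), 11 (1 equiv), second-generation Hoveyda–Grubbs catalyst (5 mol %), 1,4-benzoquinone (10 mol %), CH2Cl2, 40 °C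
Reagents that add atoms: none
Why: Olefin cross-metathesis between a rapidly and reversibly homodimerising terminal alkene (6, in excess) and a slower, branched allylic silyl ether (11) is inherently cross-selective, the ruthenium carbene tolerates esters, silyl ethers and the vinylogous ester of the pyranone, the stereocentre is a spectator, and the alkene geometry (E expected) is irrelevant because the double bond is removed in step 7.

Step 7
Reactants: 12 benzyl 6-[(3E,5R)-5-(tert-butyldimethylsilyloxy)-7-methoxy-7-oxohept-3-en-1-yl]-4-oxo-4H-pyran-2-carboxylate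
Product: 13 6-[(5S)-5-(tert-butyldimethylsilyloxy)-7-methoxy-7-oxoheptyl]-4-oxo-4H-pyran-2-carboxylic acid
Conditions: H2 (1 atm), Pd/C (10 wt %), EtOAc, rt, stopped after uptake of two equivalents of H2
Reagents that add atoms: none
Why: Heterogeneous hydrogenation saturates the 1,2-disubstituted alkene and hydrogenolyses the benzyl ester in one flask, both being much faster than reduction of the 2,6-disubstituted pyranone, while the methyl ester and the silyl ether are inert in a non-protic solvent; the configuration is unchanged and only its descriptor turns from R to S.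

Step 8
Reactants: 13 6-[(5S)-5-(tert-butyldimethylsilyloxy)-7-methoxy-7-oxoheptyl]-4-oxo-4H-pyran-2-carboxylic acid
Product: 15 methyl (S)-3-(tert-butyldimethylsilyloxy)-7-[6-(2-diazoacetyl)-4-oxo-4H-pyran-2-yl]heptanoate, via acid chloride 14 (not isolated)
Conditions: 1-chloro-N,N,2-trimethylprop-1-en-1-amine (1.1 equiv), CH2Cl2, 0 °C → rt; solution added to CH2N2 (3 equiv), Et2O, 0 °C, in the dark
Reagents that add atoms: 1-chloro-N,N,2-trimethylprop-1-en-1-amine, CC(C)=C(Cl)N(C)C (chlorine of 14); diazomethane, C=[N+]=[N-] (CHN2 unit of 15)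
Why: Acylation of diazomethane by an acid chloride (the first stage of the Arndt–Eistert sequence), with a second equivalent of CH2N2 consuming the HCl; the chloroenamine makes the acid chloride under neutral conditions, so neither the silyl ether nor the Lewis-basic pyranone carbonyl sees HCl or a Vilsmeier-type species, and only one carboxyl group is free to react.

Step 9
Reactants: 16 chloroacetaldehyde dimethyl acetal
Product: 17 methoxyacetylene
Conditions: NaNH2 (3.1 equiv), liquid NH3, −33 °C; NH3 evaporated; cold saturated aqueous NaCl, −20 → 0 °C; 17 distilled into toluene at −78 °C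
Reagents that add atoms: none
Why: Standard alkoxyacetylene synthesis, in which NaNH2 removes methanol and then HCl from the α-chloro acetal by successive β-eliminations and aqueous protonation releases the volatile alkyne, which is kept and dosed as a cold toluene solution.

Step 10
Reactants: 15 methyl (S)-3-(tert-butyldimethylsilyloxy)-7-[6-(2-diazoacetyl)-4-oxo-4H-pyran-2-yl]heptanoate; 17 methoxyacetylene
Product: 22 methyl (S)-3-(tert-butyldimethylsilyloxy)-7-(5-hydroxy-7-methoxy-4-oxo-4H-chromen-2-yl)heptanoate, via pyranonylketene 18 (not isolated), via methoxycyclobutenone 19 (not isolated), via dienylketene 20 (not isolated), via chromenedione tautomer 21 (not isolated)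
Conditions: 15 (0.03 M), 17 (5 equiv), toluene, 365 nm LED, Pyrex, 0 °C, until N2 evolution ends; argon purge to remove excess 17; then 105 °C, sealed tube
Reagents that add atoms: none
Why: Proposed new method: Excitation of the s-Z diazo ketone at 365 nm should expel N2 with concerted 1,2-shift of the pyranonyl group (Wolff rearrangement, which makes C8–C8a) to give ketene 18, whose electrophilic carbonyl carbon (C5) is attacked by the nucleophilic CH terminus of the ynol ether (C6) while the oxygen-bearing carbon (C7) closes onto the ketene CH (C8), giving the (2+2) adduct 19. On heating, 19 opens reversibly by a conrotatory 4π process to dienylketene 20, and only the isomer with the pyranonyl group turned towards the ketene can react further, so the equilibrium drains through it. Ring A then closes by a thermal disrotatory 6π electrocyclisation in which the ketene carbon bonds to pyranone C5 (C4a), the nucleophilic β-carbon of the ring enol ether O1–C6=C5, and dione 21 enolises at once because its C4a–H lies between two carbonyl groups. The closest known reaction is the diazo ketone variant of the Danheiser benzannulation (a Smith–Hoehn-type 4π/6π cascade), established for vinyl, aryl and five-membered heteroaryl diazomethyl ketones with alkoxy- and siloxyalkynes but not with a 4-pyranone as the unsaturated partner. No lasting stereocentre is created (the ring carbon of 19 and C4a of 21 are erased on aromatisation) and the remote silyloxy centre is a spectator. The two selectivities needed are secured by the components, since the polarisation of methoxyacetylene places OMe on C7 meta to the C5 hydroxyl and the ipso carbon has the ring oxygen on one side so that closure can reach only C4a, while light above 350 nm spares the pyranone chromophore and separating the cold photolysis from the heating keeps the phenol away from free ketene.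

Step 11
Reactants: 22 methyl (S)-3-(tert-butyldimethylsilyloxy)-7-(5-hydroxy-7-methoxy-4-oxo-4H-chromen-2-yl)heptanoate
Product: 23 methyl (S)-3-(tert-butyldimethylsilyloxy)-7-(5,7-dimethoxy-4-oxo-4H-chromen-2-yl)heptanoate
Conditions: MeI (5 equiv), K2CO3 (3 equiv), acetone, reflux
Reagents that add atoms: iodomethane, CI
Why: Williamson-type O-methylation, routine for hydrogen-bonded 5-hydroxychromones when excess MeI and heat are used, with a carbonate base too weak to enolise the β-silyloxy ester and trigger elimination.

Step 12
Reactants: 23 methyl (S)-3-(tert-butyldimethylsilyloxy)-7-(5,7-dimethoxy-4-oxo-4H-chromen-2-yl)heptanoate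
Product: 24 penithochromone Q, methyl (S)-7-(5,7-dimethoxy-4-oxo-4H-chromen-2-yl)-3-hydroxyheptanoate
Conditions: HF·pyridine, pyridine, THF, 0 °C → rt
Reagents that add atoms: none
Why: Fluoride-driven Si–O cleavage under buffered, mildly acidic conditions avoids the β-elimination or retro-aldol cleavage that basic fluoride could cause in a β-hydroxy ester, and the C–O bond of the stereocentre is not broken, so the S configuration is retained.

Compound list
1 | acetylacetone | CC(=O)CC(C)=O | starting material
2 | allyl bromide | C=CCBr | starting material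
3 | oct-7-ene-2,4-dione | CC(=O)CC(=O)CCC=C | intermediate
4 | dibenzyl oxalate | O=C(OCc1ccccc1)C(=O)OCc1ccccc1 | starting material
5 | benzyl 2,4,6-trioxodec-9-enoate | C=CCCC(=O)CC(=O)CC(=O)C(=O)OCc1ccccc1 | intermediate
6 | benzyl 6-(but-3-en-1-yl)-4-oxo-4H-pyran-2-carboxylate | C=CCCc1cc(=O)cc(o1)C(=O)OCc2ccccc2 | intermediate
7 | methyl acetate | COC(C)=O | starting material
8 | acrolein | C=CC=O | starting material
9 | methyl (±)-3-hydroxypent-4-enoate | COC(=O)CC(O)C=C | intermediate
10 | methyl (R)-3-hydroxypent-4-enoate | COC(=O)C[C@@H](O)C=C | intermediate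
11 | methyl (R)-3-(tert-butyldimethylsilyloxy)pent-4-enoate | COC(=O)C[C@@H](O[Si](C)(C)C(C)(C)C)C=C | intermediate
12 | benzyl 6-[(3E,5R)-5-(tert-butyldimethylsilyloxy)-7-methoxy-7-oxohept-3-en-1-yl]-4-oxo-4H-pyran-2-carboxylate | COC(=O)C[C@@H](O[Si](C)(C)C(C)(C)C)/C=C/CCc1cc(=O)cc(o1)C(=O)OCc2ccccc2 | intermediate
13 | 6-[(5S)-5-(tert-butyldimethylsilyloxy)-7-methoxy-7-oxoheptyl]-4-oxo-4H-pyran-2-carboxylic acid | COC(=O)C[C@@H](O[Si](C)(C)C(C)(C)C)CCCCc1cc(=O)cc(o1)C(=O)O | intermediate
14 | 6-[(5S)-5-(tert-butyldimethylsilyloxy)-7-methoxy-7-oxoheptyl]-4-oxo-4H-pyran-2-carbonyl chloride | COC(=O)C[C@@H](O[Si](C)(C)C(C)(C)C)CCCCc1cc(=O)cc(o1)C(=O)Cl | intermediate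
15 | methyl (S)-3-(tert-butyldimethylsilyloxy)-7-[6-(2-diazoacetyl)-4-oxo-4H-pyran-2-yl]heptanoate | COC(=O)C[C@@H](O[Si](C)(C)C(C)(C)C)CCCCc1cc(=O)cc(o1)C(=O)C=[N+]=[N-] | intermediate
16 | chloroacetaldehyde dimethyl acetal | COC(OC)CCl | starting material
17 | methoxyacetylene | COC#C | intermediate
18 | methyl (S)-3-(tert-butyldimethylsilyloxy)-7-[4-oxo-6-(2-oxoethenyl)-4H-pyran-2-yl]heptanoate (pyranonylketene) | COC(=O)C[C@@H](O[Si](C)(C)C(C)(C)C)CCCCc1cc(=O)cc(o1)C=C=O | intermediate
19 | methyl (3S)-3-(tert-butyldimethylsilyloxy)-7-[6-(2-methoxy-4-oxocyclobut-2-en-1-yl)-4-oxo-4H-pyran-2-yl]heptanoate (both epimers at the four-membered ring) | COC(=O)C[C@@H](O[Si](C)(C)C(C)(C)C)CCCCc1cc(=O)cc(o1)C2C(=O)C=C2OC | intermediate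
20 | methyl (S)-3-(tert-butyldimethylsilyloxy)-7-{6-[(1E)-2-methoxy-4-oxobuta-1,3-dien-1-yl]-4-oxo-4H-pyran-2-yl}heptanoate (reactive dienylketene isomer) | COC(=O)C[C@@H](O[Si](C)(C)C(C)(C)C)CCCCc1cc(=O)cc(o1)/C=C(OC)\C=C=O | intermediate
21 | methyl (3S)-3-(tert-butyldimethylsilyloxy)-7-(7-methoxy-4,5-dioxo-4a,5-dihydro-4H-chromen-2-yl)heptanoate (both epimers at C4a) | COC(=O)C[C@@H](O[Si](C)(C)C(C)(C)C)CCCCC1=CC(=O)C2C(=O)C=C(OC)C=C2O1 | intermediate
22 | methyl (S)-3-(tert-butyldimethylsilyloxy)-7-(5-hydroxy-7-methoxy-4-oxo-4H-chromen-2-yl)heptanoate | COC(=O)C[C@@H](O[Si](C)(C)C(C)(C)C)CCCCc1cc(=O)c2c(O)cc(OC)cc2o1 | intermediate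
23 | methyl (S)-3-(tert-butyldimethylsilyloxy)-7-(5,7-dimethoxy-4-oxo-4H-chromen-2-yl)heptanoate | COC(=O)C[C@@H](O[Si](C)(C)C(C)(C)C)CCCCc1cc(=O)c2c(OC)cc(OC)cc2o1 | intermediate
24 | penithochromone Q | COC(=O)C[C@@H](O)CCCCc1cc(=O)c2c(OC)cc(OC)cc2o1 | target

Total step count: 12
Longest linear sequence: 9 steps (3, 4, 5, 6, 7, 8, 10, 11, 12)

Steps most likely to fail

1. Step 10 (Proposed new method).
- What may go wrong: light absorbed by the acylpyranone chromophore may divert material into pyranone photorearrangement. The ketene may dimerise. The diazo ketone may add as a dipole to the ynol ether before it loses nitrogen. The 6π closure onto the pyranone edge may lag behind decay of the dienylketene.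
- Fallback: it uses only known chemistry, sets out from 11 and comes back to the route at 23, and it buys ring A instead of building it. Commercial 2'-hydroxy-4',6'-dimethoxyacetophenone is O-acylated with pent-4-enoyl chloride (pyridine, CH2Cl2) to 2-acetyl-3,5-dimethoxyphenyl pent-4-enoate F1. A Baker–Venkataraman acyl shift (KOtBu, THF) gives 1-(2-hydroxy-4,6-dimethoxyphenyl)hept-6-ene-1,3-dione F2. Cyclodehydration (H2SO4 cat., AcOH, 80 °C) gives 2-(but-3-en-1-yl)-5,7-dimethoxy-4H-chromen-4-one F3. Cross-metathesis of F3 with 11 under the conditions of step 6 gives methyl (3R,4E)-3-(tert-butyldimethylsilyloxy)-7-(5,7-dimethoxy-4-oxo-4H-chromen-2-yl)hept-4-enoate F4. Hydrogenation (H2, Pd/C, EtOAc) then gives 23.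

2. Step 6.
- What may go wrong: homodimerisation of 6 may outrun the cross reaction with the hindered allylic ether, and ruthenium hydride species may move the terminal double bond of 6 along the chain.
- Fallback: it sets out from 1 and comes back at 13, and it replaces metathesis by alkylation of a preformed pyranone with a chain whose stereocentre comes from asymmetric hydrogenation.
 - Pyranone part: acetylacetone 1 is condensed with diallyl oxalate (NaH, THF) to allyl 2,4,6-trioxoheptanoate F5, which is closed (TsOH·H2O, toluene, reflux) to allyl 6-methyl-4-oxo-4H-pyran-2-carboxylate F6.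
 - Chain part: commercial 4-(benzyloxy)butanoic acid is homologated (carbonyldiimidazole; MeO2CCH2CO2K, MgCl2, Et3N; Masamune–Brooks reaction) to methyl 6-(benzyloxy)-3-oxohexanoate F7. Noyori hydrogenation (RuCl2[(S)-BINAP], H2, MeOH) reduces it to methyl (S)-6-(benzyloxy)-3-hydroxyhexanoate F8. Silylation (TBSCl, imidazole) gives methyl (S)-6-(benzyloxy)-3-(tert-butyldimethylsilyloxy)hexanoate F9. Debenzylation (H2, Pd/C, EtOAc) gives methyl (S)-3-(tert-butyldimethylsilyloxy)-6-hydroxyhexanoate F10, and I2, PPh3 and imidazole convert this into methyl (S)-3-(tert-butyldimethylsilyloxy)-6-iodohexanoate F11.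
 - Union: deprotonation of F6 at its 6-methyl group (LiN(SiMe3)2, THF–DMPU, −78 °C) gives a vinylogous enolate that is too weakly basic to enolise the β-silyloxy ester. Its alkylation with F11 gives allyl 6-[(5S)-5-(tert-butyldimethylsilyloxy)-7-methoxy-7-oxoheptyl]-4-oxo-4H-pyran-2-carboxylate F12. Pd(PPh3)4 with morpholine then removes the allyl ester under neutral conditions to give 13.

3. Step 2.
- What may go wrong: acylation at the internal methylene group of 3 may compete with the methyl terminus, and the oxalyl end may lactonise to a five-membered ring instead of dehydrating to the six-membered pyranone.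
- Fallback: it sets out from 1 and 4 and comes back at 6, and it reverses the order so that the ring is made first from the symmetrical diketone and the chain is added second. Claisen condensation of 1 with 4 (NaH, THF), where both termini are equivalent, gives benzyl 2,4,6-trioxoheptanoate F13. Acid cyclodehydration (TsOH·H2O, toluene) gives benzyl 6-methyl-4-oxo-4H-pyran-2-carboxylate F14. Deprotonation of the 6-methyl group (LiN(SiMe3)2, THF, −78 °C) and allylation with the reactive halide 2 gives 6.

Further compounds
F1 | step 10 | 2-acetyl-3,5-dimethoxyphenyl pent-4-enoate | C=CCCC(=O)Oc1cc(OC)cc(OC)c1C(C)=O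
F2 | step 10 | 1-(2-hydroxy-4,6-dimethoxyphenyl)hept-6-ene-1,3-dione | C=CCCC(=O)CC(=O)c1c(O)cc(OC)cc1OC
F3 | step 10 | 2-(but-3-en-1-yl)-5,7-dimethoxy-4H-chromen-4-one | C=CCCc1cc(=O)c2c(OC)cc(OC)cc2o1
F4 | step 10 | methyl (3R,4E)-3-(tert-butyldimethylsilyloxy)-7-(5,7-dimethoxy-4-oxo-4H-chromen-2-yl)hept-4-enoate | COC(=O)C[C@@H](O[Si](C)(C)C(C)(C)C)/C=C/CCc1cc(=O)c2c(OC)cc(OC)cc2o1
F5 | step 6 | allyl 2,4,6-trioxoheptanoate | CC(=O)CC(=O)CC(=O)C(=O)OCC=C
F6 | step 6 | allyl 6-methyl-4-oxo-4H-pyran-2-carboxylate | Cc1cc(=O)cc(o1)C(=O)OCC=C
F7 | step 6 | methyl 6-(benzyloxy)-3-oxohexanoate | COC(=O)CC(=O)CCCOCc1ccccc1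
F8 | step 6 | methyl (S)-6-(benzyloxy)-3-hydroxyhexanoate | COC(=O)C[C@@H](O)CCCOCc1ccccc1
F9 | step 6 | methyl (S)-6-(benzyloxy)-3-(tert-butyldimethylsilyloxy)hexanoate | COC(=O)C[C@@H](O[Si](C)(C)C(C)(C)C)CCCOCc1ccccc1
F10 | step 6 | methyl (S)-3-(tert-butyldimethylsilyloxy)-6-hydroxyhexanoate | COC(=O)C[C@@H](O[Si](C)(C)C(C)(C)C)CCCO
F11 | step 6 | methyl (S)-3-(tert-butyldimethylsilyloxy)-6-iodohexanoate | COC(=O)C[C@@H](O[Si](C)(C)C(C)(C)C)CCCI
F12 | step 6 | allyl 6-[(5S)-5-(tert-butyldimethylsilyloxy)-7-methoxy-7-oxoheptyl]-4-oxo-4H-pyran-2-carboxylate | COC(=O)C[C@@H](O[Si](C)(C)C(C)(C)C)CCCCc1cc(=O)cc(o1)C(=O)OCC=C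
F13 | step 2 | benzyl 2,4,6-trioxoheptanoate | CC(=O)CC(=O)CC(=O)C(=O)OCc1ccccc1
F14 | step 2 | benzyl 6-methyl-4-oxo-4H-pyran-2-carboxylate | Cc1cc(=O)cc(o1)C(=O)OCc2ccccc2
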